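**Strategy.** Ring A (C1–C6) of the target has cis carbon substituents on C1 (C7) and on quaternary C6 (pyranone carbon C6′), oxygen on C3 and a C4=C5 double bond. This is the pattern of a cis-locked 3-methylbutenolide (C6=C1, lactone carbons C6′ and C7) joined to a 1-methoxy-3-silyloxydiene (C2–C5). One thermal Diels–Alder reaction forms C1–C2 and C5–C6, closes ring A and sets C1 and C6 under control of a menthyl acetal on C7; loss of methanol then unveils the enone. Afterwards C2/C3 are oxygenated on the convex face, the lactone acetal is unravelled into C7 (side chain, C9 from an Evans aldol fragment) and C6′ (pyranone), and the epoxide is closed late.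

Key step: step 4

Labels: side chain C7(Me)=C8–C9(Me)–C10(=O)–C11–C12; C6′ is the butenolide carbonyl carbon on C6; "upper face" of ring A is the face carrying C7 and C6′.

Assumption: enone 1 is taken as a catalogue compound, and the (5S) acetal epimer 6 is taken to be the one that crystallises, by analogy with the parent 5-menthyloxyfuranone.

Step 1
Reactants: 1 (E)-1-methoxy-2-methylpent-1-en-3-one
Product: 2 tert-butyl{[(1E,3Z)-1-methoxy-2-methylpenta-1,3-dien-3-yl]oxy}dimethylsilane
Conditions: TBSOTf, Et3N, Et2O, 0 °C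
Reagents that add atoms: tert-butyldimethylsilyl triflate, CC(C)(C)[Si](C)(C)OS(=O)(=O)C(F)(F)F
Why: Soft enolisation and O-silylation of the ethyl ketone (silyl enol ether formation) should give the dienol ether, the amine/silyl triflate conditions favouring the (Z)-enol ether whose terminal methyl lies outside the s-cis diene.

Step 2
Reactants: 3 3-methylfuran-2-carboxylic acid
Product: 4 5-hydroxy-3-methylfuran-2(5H)-one (racemic)
Conditions: O2, rose bengal (cat.), visible light, MeOH, rt
Reagents that add atoms: dioxygen, O=O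
Why: Dye-sensitised photooxygenation (singlet-oxygen [4+2] addition to the furan, then decarboxylative collapse of the endoperoxide) should deliver the α-methyl γ-hydroxybutenolide.

Step 3
Reactants: 4 5-hydroxy-3-methylfuran-2(5H)-one; 5 (+)-menthol
Product: 6 (5S)-5-(d-menthyloxy)-3-methylfuran-2(5H)-one
Conditions: CSA (cat.), toluene, reflux (−H2O); crystallisation from hexane, mother liquor re-equilibrated with acid
Reagents that add atoms: none
Why: Acid-catalysed acetalisation of the lactol gives both C7 epimers, which interconvert through the oxocarbenium ion, so crystallisation of the (5S) epimer sets the acetal centre by crystallisation-driven epimerisation.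

Step 4
Reactants: 2 silyloxydiene; 6 menthyloxybutenolide
Product: 7 cis-fused cycloadduct (lactone acetal; C3 silyl enol ether; C5 methoxy)
Conditions: toluene, BHT (cat.), 120 °C, sealed tube
Reagents that add atoms: none
Why: The diene and the butenolide combine in a concerted but asynchronous [4+2] cycloaddition in which the enol-ether terminus C2 bonds to the butenolide β-carbon C1 ahead of the C5–C6 bond to the α-carbon. The closest known reaction type is the thermal Diels–Alder reaction of 5-alkoxyfuran-2(5H)-ones with 2-silyloxy- and 1-alkoxy-3-silyloxydienes. Ring A is closed by intermolecular annulation, both σ-bonds forming suprafacially on each partner, so the fusion to the lactone is necessarily cis. C1 and C6 are set by approach of the diene to the butenolide face anti to the menthyloxy group on C7, while C2 and C5 follow from the (1E,3Z) diene geometry and endo placement of the lactone and are both erased later (C5 by elimination, C2 by enolisation). The step needs regioselectivity and π-facial selectivity: the 3-silyloxy and 1-methoxy donors make C2 the nucleophilic terminus and the acetal substituent blocks one face, whereas endo/exo selectivity is not required.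

Step 5
Reactants: 7 cycloadduct
Product: 9 enone lactone acetal (C3 ketone; C4=C5), via β-methoxy ketone 8 (not isolated)
Conditions: 0.5 M aq HCl, THF, 0 °C → rt
Reagents that add atoms: none
Why: Silyl enol ether hydrolysis followed by acid-promoted β-elimination of methanol should give the enone, the lactone acetal being inert to cold dilute acid and both C2 epimers being usable because C2 is enolised next.

Step 6
Reactants: 9 enone lactone acetal
Product: 11 C2-hydroxy enone (hydroxyl trans to C7), via potassium dienolate 10 (not isolated)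
Conditions: KN(SiMe3)2, THF, −78 °C; then 2-(phenylsulfonyl)-3-phenyloxaziridine, −78 °C
Reagents that add atoms: trans-2-(phenylsulfonyl)-3-phenyloxaziridine, O=S(=O)(c1ccccc1)N1OC1c1ccccc1
Why: Kinetic α′-deprotonation (C2–H is the only enolisable hydrogen) and Davis oxaziridine hydroxylation should deliver oxygen to the convex face of the cis-fused bicycle, anti to the lactone ring, placing the C2 hydroxyl on the lower face and the C2 methyl cis to C7.

Step 7
Reactants: 11 C2-hydroxy enone
Product: 12 trans-C2/C3 diol (C3 hydroxyl cis to C7)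
Conditions: NaBH4, CeCl3·7H2O, MeOH, −78 °C
Reagents that add atoms: none
Why: Luche 1,2-reduction should add hydride to the convex face, anti to the C2 methyl and the lactone ring and syn to the coordinating C2 hydroxyl, so the new C3 hydroxyl is trans to the C2 hydroxyl.

Step 8
Reactants: 12 trans diol
Product: 13 C2/C3 bis(triethylsilyl) ether
Conditions: TESOTf, 2,6-lutidine, CH2Cl2, −78 → 0 °C
Reagents that add atoms: triethylsilyl triflate, CC[Si](CC)(CC)OS(=O)(=O)C(F)(F)F
Why: Silyl triflate silylation protects both the secondary allylic and the hindered tertiary alcohol without generating an alkoxide that could attack the lactone on the same face.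

Step 9
Reactants: 13 bis-TES lactone acetal
Product: 14 1,4-diol (C7H2OH on C1; C6′H2OH on C6)
Conditions: LiAlH4, THF, 0 °C
Reagents that add atoms: none
Why: Hydride reduction of the lactone acetal (ester reduction, collapse of the hemiacetal and reduction of the liberated aldehyde) should give the diol and release the auxiliary without touching a stereocentre, since C6 is quaternary and the transient C7 aldehyde is reduced at once.

Step 10
Reactants: 14 1,4-diol
Product: 16 transposed γ-lactone (C7 carbonyl; C6′H2–O), via lactol 15 (not isolated)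
Conditions: [Cu(MeCN)4]OTf (cat.), 2,2′-bipyridine, TEMPO, N-methylimidazole, air, MeCN, rt
Reagents that add atoms: none
Why: Copper/nitroxyl aerobic oxidative lactonisation of a diol should oxidise the C7 carbinol on tertiary C1 in preference to the neopentyl carbinol on C6, the hydroxy aldehyde closing to the lactol, which is oxidised to the lactone.

Step 11
Reactants: 17 (S)-4-benzyl-3-propionyloxazolidin-2-one; 18 propanal
Product: 20 (4S)-4-benzyl-3-[(2S,3R)-3-hydroxy-2-methylpentanoyl]oxazolidin-2-one, via boron enolate 19 (not isolated)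
Conditions: Bu2BOTf, Et3N, CH2Cl2, −78 → 0 °C; then 18, −78 → 0 °C; H2O2, pH 7 buffer, MeOH
Reagents that add atoms: none
Why: Evans syn-aldol reaction, in which the (Z)-boron enolate reacts through a Zimmerman–Traxler transition state on the face away from the benzyl group, sets the future C9 (the C10 carbinol centre is later oxidised).

Step 12
Reactants: 20 aldol adduct
Product: 21 (4S)-4-benzyl-3-[(2S,3R)-3-(tert-butyldimethylsilyloxy)-2-methylpentanoyl]oxazolidin-2-one
Conditions: TBSOTf, 2,6-lutidine, CH2Cl2, 0 °C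
Reagents that add atoms: tert-butyldimethylsilyl triflate, CC(C)(C)[Si](C)(C)OS(=O)(=O)C(F)(F)F
Why: Silyl ether formation blocks retro-aldol cleavage and carries the C10 oxygen in masked form to the last step.

Step 13
Reactants: 21 silylated aldol adduct
Product: 22 (2R,3R)-3-(tert-butyldimethylsilyloxy)-2-methylpentan-1-ol
Conditions: LiBH4, MeOH (1 equiv), THF, 0 °C
Reagents that add atoms: none
Why: Reductive cleavage of the N-acyl oxazolidinone with lithium borohydride gives the primary alcohol and returns the auxiliary without epimerising the α-centre.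

Step 14
Reactants: 22 primary alcohol
Product: 23 tert-butyl{[(2S,3R)-1-iodo-2-methylpentan-3-yl]oxy}dimethylsilane
Conditions: I2, PPh3, imidazole, CH2Cl2, 0 °C → rt
Reagents that add atoms: iodine, II
Why: Appel-type iodination replaces the primary hydroxyl by SN2 at the CH2 group, leaving both stereocentres untouched.

Step 15
Reactants: 16 transposed γ-lactone; 23 iodide
Product: 26 C7 ketone (C8–C12 chain attached; C6′H2OTES), via alkyllithium 24 (not isolated), via lithium alkoxide 25 (not isolated)
Conditions: 23, t-BuLi (2 equiv), Et2O, −78 °C; then 16, THF, −78 → −20 °C; then TESCl, DMAP, −20 °C → rt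
Reagents that add atoms: chlorotriethylsilane, CC[Si](CC)(CC)Cl
Why: Iodine–lithium exchange and single addition of the alkyllithium to the lactone (the tetrahedral alkoxide persists until the organolithium is consumed), followed by O-silylation of the ring-opened primary alkoxide, form the C7–C8 bond and bring in C9 unchanged from fragment 23.

Step 16
Reactants: 26 C7 ketone
Product: 28 (Z)-C7 enol triflate, via potassium enolate 27 (not isolated)
Conditions: KN(SiMe3)2, THF, −78 °C; then PhNTf2, −78 → 0 °C
Reagents that add atoms: N-phenylbis(trifluoromethanesulfonimide), O=S(=O)(N(c1ccccc1)S(=O)(=O)C(F)(F)F)C(F)(F)F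
Why: Enolisation/O-triflation should occur at the C8 methylene (the C1 methine is buried between two fully substituted carbons), and the very bulky ring substituent on the carbonyl enforces the (Z)-enolate, so the triflate oxygen and C9 are cis.

Step 17
Reactants: 28 enol triflate
Product: 29 (E)-C7=C8 alkene (C7 methyl; C6′H2OTES)
Conditions: MeZnCl, Pd(PPh3)4 (cat.), THF, 50 °C
Reagents that add atoms: methylzinc chloride, C[Zn]Cl
Why: Negishi cross-coupling of an alkenyl triflate proceeds with retention of alkene geometry, so the new C7 methyl is cis to C9 and the alkene is (E) as in the target.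

Step 18
Reactants: 29 alkene with primary TES ether
Product: 30 C6′ aldehyde
Conditions: (COCl)2, DMSO, CH2Cl2, −78 → −30 °C; then Et3N, → 0 °C
Reagents that add atoms: none
Why: Swern oxidation of a primary triethylsilyl ether, a known selective oxidative desilylation, converts the C6′H2OTES group directly into the aldehyde while secondary and tertiary silyl ethers persist, and the aldehyde has no α-hydrogen to epimerise.

Step 19
Reactants: 30 C6′ aldehyde; 31 methyl 2-methyl-3-oxopentanoate
Product: 33 aldol adduct (δ-hydroxy β-keto ester on C6), via dianion 32 (not isolated)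
Conditions: 31, NaH, THF, 0 °C; n-BuLi, 0 °C; then 30, −78 °C
Reagents that add atoms: none
Why: Aldol addition of the β-keto ester dianion through its terminal carbon to the non-enolisable aldehyde builds the full pyranone carbon chain, the new centres being mixtures that disappear in the next two steps.

Step 20
Reactants: 33 aldol adduct
Product: 34 β,δ-diketo ester
Conditions: Dess–Martin periodinane, NaHCO3, CH2Cl2, rt
Reagents that add atoms: none
Why: Dess–Martin oxidation of the secondary alcohol gives the 1,3,5-tricarbonyl system under neutral conditions that spare the silyl ethers and alkenes.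

Step 21
Reactants: 34 β,δ-diketo ester
Product: 35 4-hydroxy-3,5-dimethyl-2-pyranone (C6′ on C6)
Conditions: DBU, toluene, rt → 50 °C
Reagents that add atoms: none
Why: Base-mediated cyclisation (6-exo-trig lactonisation of the C6′ enol oxygen onto the ester with loss of methanol) gives the hydroxypyranone.

Step 22
Reactants: 35 hydroxypyranone
Product: 36 2-methoxy-3,5-dimethyl-4-pyranone
Conditions: MeOTf, 2,6-di-tert-butyl-4-methylpyridine, CH2Cl2, 0 °C → rt
Reagents that add atoms: methyl triflate, COS(=O)(=O)C(F)(F)F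
Why: O-Methylation of the neutral 4-hydroxy-2-pyranone with a hard methylating agent occurs at the C2′ carbonyl oxygen (regioselective alkylation of hydroxypyranones), giving the 2-methoxy-4-pyranone of the target.

Step 23
Reactants: 36 methoxypyranone
Product: 37 C3 alcohol (C2 OTES and C10 OTBS kept)
Conditions: PPTS, MeOH/CH2Cl2, 0 °C
Reagents that add atoms: none
Why: Acid-catalysed methanolysis removes the secondary allylic TES ether faster than the tertiary TES and the secondary TBS ether (graded silyl ether lability).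

Step 24
Reactants: 37 C3 alcohol
Product: 39 epoxy alcohol (C2/C3 epoxide; C10 hydroxyl), via mesylate 38 (not isolated)
Conditions: Ms2O, Et3N, DMAP (cat.), CH2Cl2, −30 °C; then Bu4NF, THF, −30 °C → rt
Reagents that add atoms: none
Why: Sulfonylation of the C3 hydroxyl and fluoride-induced desilylation let the liberated C2 alkoxide displace the trans mesylate (intramolecular SN2, 3-exo-tet, inversion at C3), closing the epoxide on the lower face while the same fluoride frees the C10 alcohol; chloride-free Ms2O avoids allylic chloride formation.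

Step 25
Reactants: 39 epoxy alcohol
Product: 40 target CNP0336888.3
Conditions: Dess–Martin periodinane, NaHCO3, CH2Cl2, 0 °C → rt
Reagents that add atoms: none
Why: Buffered Dess–Martin oxidation converts the C10 alcohol into the ethyl ketone under non-enolising conditions, so the allylic α-centre C9 keeps its configuration.

**Compound list**

1 | (E)-1-methoxy-2-methylpent-1-en-3-one | CO/C=C(\C)C(=O)CC | starting material
2 | tert-butyl{[(1E,3Z)-1-methoxy-2-methylpenta-1,3-dien-3-yl]oxy}dimethylsilane | CO/C=C(\C)/C(O[Si](C)(C)C(C)(C)C)=C/C | intermediate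
3 | 3-methylfuran-2-carboxylic acid | Cc1ccoc1C(=O)O | starting material
4 | 5-hydroxy-3-methylfuran-2(5H)-one (racemic) | CC1=CC(O)OC1=O | intermediate
5 | (+)-menthol, (1S,2R,5S)-5-methyl-2-(propan-2-yl)cyclohexan-1-ol | CC(C)[C@H]1CC[C@H](C)C[C@@H]1O | starting material
6 | (5S)-3-methyl-5-{[(1S,2R,5S)-5-methyl-2-(propan-2-yl)cyclohexyl]oxy}furan-2(5H)-one | O=C1O[C@H](O[C@H]2C[C@@H](C)CC[C@@H]2C(C)C)C=C1C | intermediate
7 | cycloadduct: ring A cis-fused to the γ-lactone acetal (C6–C6′(=O)–O–C7H(O-menthyl)–C1); C3 OTBS enol ether (C3=C4); C2-Me, C5-OMe on the upper face; C6-Me lower face; O-menthyl anti to C2 | O=C1O[C@H](O[C@H]3C[C@@H](C)CC[C@@H]3C(C)C)[C@H]2[C@@H](C)C(O[Si](C)(C)C(C)(C)C)=C(C)[C@@H](OC)[C@@]12C | intermediate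
8 | β-methoxy ketone (C3 ketone, C5-OMe) of the same bicycle | O=C1O[C@H](O[C@H]3C[C@@H](C)CC[C@@H]3C(C)C)[C@H]2[C@@H](C)C(=O)C(C)[C@@H](OC)[C@@]12C | intermediate (not isolated)
9 | enone lactone acetal (C3=O, C4=C5) | O=C1O[C@H](O[C@H]3C[C@@H](C)CC[C@@H]3C(C)C)[C@H]2[C@@H](C)C(=O)C(C)=C[C@@]12C | intermediate
10 | potassium C2=C3 dienolate of 9 | [K+].O=C1O[C@H](O[C@H]3C[C@@H](C)CC[C@@H]3C(C)C)[C@H]2C(C)=C([O-])C(C)=C[C@@]12C | intermediate (not isolated)
11 | C2-hydroxy enone (C2-OH lower face, C2-Me upper face) | O=C1O[C@H](O[C@H]3C[C@@H](C)CC[C@@H]3C(C)C)[C@H]2[C@](C)(O)C(=O)C(C)=C[C@@]12C | intermediate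
12 | trans-C2/C3 diol (C3-OH upper face) | O=C1O[C@H](O[C@H]3C[C@@H](C)CC[C@@H]3C(C)C)[C@H]2[C@](C)(O)[C@@H](O)C(C)=C[C@@]12C | intermediate
13 | C2/C3 bis(triethylsilyl) ether of 12 | O=C1O[C@H](O[C@H]3C[C@@H](C)CC[C@@H]3C(C)C)[C@H]2[C@](C)(O[Si](CC)(CC)CC)[C@@H](O[Si](CC)(CC)CC)C(C)=C[C@@]12C | intermediate
14 | 1,4-diol: C7H2OH on C1 and C6′H2OH on C6 (cis), C2/C3 bis-TES | OC[C@H]1[C@](C)(O[Si](CC)(CC)CC)[C@@H](O[Si](CC)(CC)CC)C(C)=C[C@@]1(C)CO | intermediate
15 | lactol (C7 hemiacetal bridged to C6′H2–O) | OC3[C@H]1[C@](C)(O[Si](CC)(CC)CC)[C@@H](O[Si](CC)(CC)CC)C(C)=C[C@@]1(C)CO3 | intermediate (not isolated)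
16 | transposed cis-fused γ-lactone (C7 carbonyl on C1, C6′H2–O on C6), C2/C3 bis-TES | O=C3[C@H]1[C@](C)(O[Si](CC)(CC)CC)[C@@H](O[Si](CC)(CC)CC)C(C)=C[C@@]1(C)CO3 | intermediate
17 | (S)-4-benzyl-3-propionyloxazolidin-2-one | CCC(=O)N1C(=O)OC[C@@H]1Cc1ccccc1 | starting material
18 | propanal | CCC=O | starting material
19 | (Z)-dibutylboron enolate of 17 | C/C=C(\OB(CCCC)CCCC)N1C(=O)OC[C@@H]1Cc1ccccc1 | intermediate (not isolated)
20 | (4S)-4-benzyl-3-[(2S,3R)-3-hydroxy-2-methylpentanoyl]oxazolidin-2-one | CC[C@@H](O)[C@H](C)C(=O)N1C(=O)OC[C@@H]1Cc1ccccc1 | intermediate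
21 | (4S)-4-benzyl-3-[(2S,3R)-3-(tert-butyldimethylsilyloxy)-2-methylpentanoyl]oxazolidin-2-one | CC[C@@H](O[Si](C)(C)C(C)(C)C)[C@H](C)C(=O)N1C(=O)OC[C@@H]1Cc1ccccc1 | intermediate
22 | (2R,3R)-3-(tert-butyldimethylsilyloxy)-2-methylpentan-1-ol | CC[C@@H](O[Si](C)(C)C(C)(C)C)[C@H](C)CO | intermediate
23 | tert-butyl{[(2S,3R)-1-iodo-2-methylpentan-3-yl]oxy}dimethylsilane | CC[C@@H](O[Si](C)(C)C(C)(C)C)[C@H](C)CI | intermediate
24 | alkyllithium from 23 (C8–Li) | CC[C@@H](O[Si](C)(C)C(C)(C)C)[C@H](C)C[Li] | intermediate (not isolated)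
25 | lithium C6′ alkoxide of the ring-opened C7 ketone | [Li+].CC[C@@H](O[Si](C)(C)C(C)(C)C)[C@H](C)CC(=O)[C@H]1[C@](C)(O[Si](CC)(CC)CC)[C@@H](O[Si](CC)(CC)CC)C(C)=C[C@@]1(C)C[O-] | intermediate (not isolated)
26 | C7 ketone with chain C8H2–C9H(Me)–C10H(OTBS)–Et; C6′H2OTES; C2/C3 bis-TES | CC[C@@H](O[Si](C)(C)C(C)(C)C)[C@H](C)CC(=O)[C@H]1[C@](C)(O[Si](CC)(CC)CC)[C@@H](O[Si](CC)(CC)CC)C(C)=C[C@@]1(C)CO[Si](CC)(CC)CC | intermediate
27 | potassium (Z)-enolate of 26 (C7=C8) | [K+].CC[C@@H](O[Si](C)(C)C(C)(C)C)[C@H](C)/C=C(\[O-])[C@H]1[C@](C)(O[Si](CC)(CC)CC)[C@@H](O[Si](CC)(CC)CC)C(C)=C[C@@]1(C)CO[Si](CC)(CC)CC | intermediate (not isolated)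
28 | (Z)-C7 enol triflate (OTf cis to C9) | CC[C@@H](O[Si](C)(C)C(C)(C)C)[C@H](C)/C=C(\OS(=O)(=O)C(F)(F)F)[C@H]1[C@](C)(O[Si](CC)(CC)CC)[C@@H](O[Si](CC)(CC)CC)C(C)=C[C@@]1(C)CO[Si](CC)(CC)CC | intermediate
29 | (E)-C7(Me)=C8 alkene; C6′H2OTES | CC[C@@H](O[Si](C)(C)C(C)(C)C)[C@H](C)/C=C(\C)[C@H]1[C@](C)(O[Si](CC)(CC)CC)[C@@H](O[Si](CC)(CC)CC)C(C)=C[C@@]1(C)CO[Si](CC)(CC)CC | intermediate
30 | C6′ aldehyde on C6 | CC[C@@H](O[Si](C)(C)C(C)(C)C)[C@H](C)/C=C(\C)[C@H]1[C@](C)(O[Si](CC)(CC)CC)[C@@H](O[Si](CC)(CC)CC)C(C)=C[C@@]1(C)C=O | intermediate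
31 | methyl 2-methyl-3-oxopentanoate | CCC(=O)C(C)C(=O)OC | starting material
32 | sodium lithium dianion of 31 | [Na+].[Li+].CC=C([O-])C(C)=C([O-])OC | intermediate (not isolated)
33 | aldol adduct: C6′H(OH)–CH(Me)–C(=O)–CH(Me)–CO2Me on C6 (epimer mixture in the new chain) | CC[C@@H](O[Si](C)(C)C(C)(C)C)[C@H](C)/C=C(\C)[C@H]1[C@](C)(O[Si](CC)(CC)CC)[C@@H](O[Si](CC)(CC)CC)C(C)=C[C@@]1(C)C(O)C(C)C(=O)C(C)C(=O)OC | intermediate
34 | β,δ-diketo ester | CC[C@@H](O[Si](C)(C)C(C)(C)C)[C@H](C)/C=C(\C)[C@H]1[C@](C)(O[Si](CC)(CC)CC)[C@@H](O[Si](CC)(CC)CC)C(C)=C[C@@]1(C)C(=O)C(C)C(=O)C(C)C(=O)OC | intermediate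
35 | 4-hydroxy-3,5-dimethyl-2-pyranone attached through C6′ to C6 | CC[C@@H](O[Si](C)(C)C(C)(C)C)[C@H](C)/C=C(\C)[C@H]1[C@](C)(O[Si](CC)(CC)CC)[C@@H](O[Si](CC)(CC)CC)C(C)=C[C@@]1(C)c1oc(=O)c(C)c(O)c1C | intermediate
36 | 2-methoxy-3,5-dimethyl-4-pyranone; C2/C3 bis-TES; C10 OTBS | CC[C@@H](O[Si](C)(C)C(C)(C)C)[C@H](C)/C=C(\C)[C@H]1[C@](C)(O[Si](CC)(CC)CC)[C@@H](O[Si](CC)(CC)CC)C(C)=C[C@@]1(C)c1oc(OC)c(C)c(=O)c1C | intermediate
37 | C3 alcohol (upper face); C2 OTES; C10 OTBS | CC[C@@H](O[Si](C)(C)C(C)(C)C)[C@H](C)/C=C(\C)[C@H]1[C@](C)(O[Si](CC)(CC)CC)[C@@H](O)C(C)=C[C@@]1(C)c1oc(OC)c(C)c(=O)c1C | intermediate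
38 | C3 methanesulfonate of 37 | CC[C@@H](O[Si](C)(C)C(C)(C)C)[C@H](C)/C=C(\C)[C@H]1[C@](C)(O[Si](CC)(CC)CC)[C@@H](OS(C)(=O)=O)C(C)=C[C@@]1(C)c1oc(OC)c(C)c(=O)c1C | intermediate (not isolated)
39 | epoxy alcohol: C2/C3 epoxide on the lower face, C10 hydroxyl | CC[C@@H](O)[C@H](C)/C=C(\C)[C@H]1[C@]2(C)O[C@@H]2C(C)=C[C@@]1(C)c1oc(OC)c(C)c(=O)c1C | intermediate
40 | 2-methoxy-3,5-dimethyl-6-{(1R,4R,5R,6S)-2,4,6-trimethyl-5-[(2E,4R)-4-methyl-5-oxohept-2-en-2-yl]-7-oxabicyclo[4.1.0]hept-2-en-4-yl}-4H-pyran-4-one | CCC(=O)[C@H](C)/C=C(\C)[C@H]1[C@]2(C)O[C@@H]2C(C)=C[C@@]1(C)c1oc(OC)c(C)c(=O)c1C | target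

**Step count.** 25 steps in total. The longest linear sequence is 20 steps (3 → 40: steps 2–10 and 15–25). Step 1 (diene) and steps 11–14 (fragment 23) are side branches.

**Steps most likely to fail**

1. Step 4 (cycloaddition). What may go wrong: both bonds form at substituted carbons, so cycloaddition may be slower than thermal decomposition of the diene, or facial control may erode at the temperature needed. Fallback, from 6 back to 9: the less hindered diene tert-butyldimethyl{[(3Z)-2-methylpenta-1,3-dien-3-yl]oxy}silane F1 (from commercial 2-methylpent-1-en-3-one, TBSOTf, Et3N) is heated with 6 (toluene, 130 °C, sealed tube). Its CH2 terminus bonds to C6, and the expected anti adduct is the C3 silyl enol ether F2, which has CH2 at C5. Saegusa oxidation of F2 (Pd(OAc)2, MeCN, rt) then introduces the C4=C5 double bond and gives enone 9.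

2. Step 10 (oxidative lactonisation). What may go wrong: poor site selectivity between two hindered primary carbinols, with oxidation starting at the neopentyl C6′ carbinol and placing the lactone carbonyl on the wrong carbon. Fallback, from 13 back to 26: saponification of the lactone acetal (LiOH, THF/H2O, 0 °C; then dilute acid) releases menthol and gives the cis-fused hydroxy lactone F3, a masked C7 aldehyde/C6′ acid. Its sodium salt (NaH, THF) is treated with alkyllithium 24 at −78 °C, which adds to the unmasked C7 aldehyde, and acidic work-up closes the γ-lactone F4. LiAlH4 reduction gives the diol F5, in which C7 carries a secondary and C6′ a primary hydroxyl. TESCl/imidazole then silylates only the primary one to give the silyl ether F6, and Dess–Martin oxidation of the secondary alcohol gives ketone 26. The two carbons are thus told apart by alcohol class instead of by hindrance.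

3. Step 22 (O-methylation). What may go wrong: poor regioselectivity of alkylation, with methylation at the C4′ oxygen leading to the isomeric 4-methoxy-2-pyranone. Fallback, from 34 back to 36: the β,δ-diketo ester 34 is cyclodehydrated directly with PPh3/CCl4 in THF. This is a known one-step conversion of 3,5-dioxo methyl esters into 2-methoxy-4-pyranones, in which the ester methoxy group is retained and the ring closes through the C6′ enol oxygen. Steps 21 and 22 are bypassed and no new isolated compound is made.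

**Further compounds**

F1 | step 4 | tert-butyldimethyl{[(3Z)-2-methylpenta-1,3-dien-3-yl]oxy}silane | C=C(C)/C(O[Si](C)(C)C(C)(C)C)=C/C
F2 | step 4 | cis-fused cycloadduct with C3 OTBS enol ether and C5H2 (lactone acetal as in 7) | O=C1O[C@H](O[C@H]3C[C@@H](C)CC[C@@H]3C(C)C)[C@H]2[C@@H](C)C(O[Si](C)(C)C(C)(C)C)=C(C)C[C@@]12C
F3 | step 10 | cis-fused hydroxy lactone (C7 hemiacetal, C6′ lactone carbonyl), C2/C3 bis-TES | O=C1OC(O)[C@H]2[C@](C)(O[Si](CC)(CC)CC)[C@@H](O[Si](CC)(CC)CC)C(C)=C[C@@]12C
F4 | step 10 | γ-lactone with the C8–C12 chain on C7 (C6′ carbonyl), C7 epimers | O=C1OC(C[C@@H](C)[C@@H](CC)O[Si](C)(C)C(C)(C)C)[C@H]2[C@](C)(O[Si](CC)(CC)CC)[C@@H](O[Si](CC)(CC)CC)C(C)=C[C@@]12C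
F5 | step 10 | diol with secondary C7 hydroxyl and primary C6′ hydroxyl | CC[C@@H](O[Si](C)(C)C(C)(C)C)[C@H](C)CC(O)[C@H]1[C@](C)(O[Si](CC)(CC)CC)[C@@H](O[Si](CC)(CC)CC)C(C)=C[C@@]1(C)CO
F6 | step 10 | C6′ triethylsilyl ether of F5 | CC[C@@H](O[Si](C)(C)C(C)(C)C)[C@H](C)CC(O)[C@H]1[C@](C)(O[Si](CC)(CC)CC)[C@@H](O[Si](CC)(CC)CC)C(C)=C[C@@]1(C)CO[Si](CC)(CC)CC
F0 | step 22 | none | none
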